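**Plan**

1. Numbering: C1 is the lactone carbonyl, C7 the lactone carbinol, C8/C10 the cyclopropane CH carbons, C11 and C14 the carbinols, C22 the methyl. The retrosynthesis first cuts C11–C12, giving cyclopropyl aldehyde 7 and alkyne 15.
2. It then cuts the eight-membered lactone at C1–C2 and C6–C7 (with C1–O), giving aldehyde 4, vinylcyclopropane 5 and CO.
3. Enabling feature: in the oxocin-2-one ring the five carbons C2–C6, with the Z alkene C4=C5, lie between acyl carbon C1 and carbinol carbon C7. That run is a ring-opened vinylcyclopropane, and C7–O–C1(=O) is an aldehyde plus CO.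
4. Forward order: the cyclopropane ring is made first, the lactone ring is then made in one carbonylative (5+2+1) event, and the C12–C22 chain (from a silylpropynal by propargylation, skipped-diyne coupling and semi-hydrogenation) is joined last at C11–C12.
5. Stereochemistry: C8/C10 come from a ligand-controlled Simmons–Smith reaction, C7 from the chiral rhodium catalyst of the key step, C14 from a chiral phosphoric acid propargylation, and C11 from a (+)-MIB-catalysed alkenylzinc addition.
6. Alkene geometry: the ring Z alkene is fixed by the metallacycle, the E alkene by syn-hydroboration, and the chain Z alkenes by syn-hydrogenation.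

Key step: step 4

Remark: the sense of induction of the chiral ligands in steps 2, 6 and 11 is assigned from the accepted model of each catalyst; should one prove opposite, the antipodal ligand is used without other change.

**Route**

Step 1
Reactants: 1 (E)-4,4-dimethoxybut-2-enal
Product: 2 (E)-4,4-dimethoxybut-2-en-1-ol
Conditions: NaBH4, CeCl3·7H2O, MeOH, 0 °C
Reagents that add atoms: none
Why: Luche-type 1,2-reduction of the enal, which leaves the E alkene and the acetal untouched and creates no stereocentre.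

Step 2
Reactants: 2 (E)-4,4-dimethoxybut-2-en-1-ol
Product: 3 [(1R,2R)-2-(dimethoxymethyl)cyclopropyl]methanol
Conditions: Et2Zn, CH2I2, DME, CH2Cl2, −10 °C [gives Zn(CH2I)2·DME]; (4S,5S)-2-butyl-N,N,N′,N′-tetramethyl-1,3,2-dioxaborolane-4,5-dicarboxamide (1.2 equiv), −10 °C → rt
Reagents that add atoms: diiodomethane, ICI
Why: Charette asymmetric Simmons–Smith cyclopropanation, in which the zinc alkoxide of 2 bound to the chiral dioxaborolane directs stereospecific syn CH2 transfer to one alkene face, so the E alkene gives the trans ring and the ligand sets C8 and C10 (both R).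

Step 3
Reactants: 3 [(1R,2R)-2-(dimethoxymethyl)cyclopropyl]methanol
Product: 4 (1R,2R)-2-(dimethoxymethyl)cyclopropane-1-carbaldehyde
Conditions: (nPr4N)RuO4 (5 mol%), NMO, 4 Å MS, CH2Cl2, rt
Reagents that add atoms: none
Why: Ley–Griffith oxidation of the primary alcohol under neutral conditions, which spare the acetal and the configurationally stable cyclopropane centres.

Step 4
Reactants: 4 (1R,2R)-2-(dimethoxymethyl)cyclopropane-1-carbaldehyde, 5 vinylcyclopropane
Product: 6 (5Z,8R)-8-[(1R,2R)-2-(dimethoxymethyl)cyclopropyl]-3,4,7,8-tetrahydro-2H-oxocin-2-one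
Conditions: [Rh(cod)Cl]2 (5 mol%), BINAP (11 mol%, enantiomer matched to the required C7 configuration), AgSbF6 (10 mol%), CO/N2 (1:4, 1 atm), 5 (5 equiv), 1,2-dichloroethane, 70 °C, sealed vessel
Reagents that add atoms: carbon monoxide, [C-]#[O+]
Why: Proposed new method: a carbonylative hetero-(5+2+1) cycloaddition in which monovalent rhodium inserts into the cyclopropane C–C bond of 5 to give a σ-alkyl/π-allyl metallacycle of trivalent rhodium, whose allyl terminus (future C6) adds to the aldehyde carbon of 4 (C6–C7) to give an eight-membered oxa-rhodacycle, after which CO inserts into the Rh–C2 bond (C1–C2) and acyl–alkoxide reductive elimination releases the lactone. The closest known reaction types are the rhodium-catalysed (5+2+1) cycloaddition of vinylcyclopropanes, a π-component and CO to cyclooctenones and the hetero-Pauson–Khand (2+2+1) lactone synthesis from a C=O group, an alkene and CO, so the only new element is an aldehyde as the two-atom partner. The oxocin-2-one ring is closed as a formal 5+2+1 ring synthesis, its last bond (C1–O) by reductive elimination from a nine-membered acyl-alkoxy rhodacycle, and the C4=C5 alkene must be Z because it is formed inside the metallacycle. C7 is the only new stereocentre and is set by the chiral bisphosphine (catalyst control, addition to the Re face of the aldehyde); the weak bias of the trans-cyclopropane should be overridden, and a C7 epimer would be a separable diastereomer. The step needs chemoselectivity for aldehyde insertion over direct carbonylation of the metallacycle (cyclohexenone), β-hydride loss and aldehyde decarbonylation, which a low CO partial pressure, excess 5 and a high concentration of the unhindered aldehyde should secure. The regiochemistry (carbonyl carbon to the allyl terminus, oxygen to rhodium) follows from the polarity of allyl–metal addition to C=O.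

Step 5
Reactants: 6 (5Z,8R)-8-[(1R,2R)-2-(dimethoxymethyl)cyclopropyl]-3,4,7,8-tetrahydro-2H-oxocin-2-one
Product: 7 (1R,2R)-2-[(2R,4Z)-8-oxo-3,6,7,8-tetrahydro-2H-oxocin-2-yl]cyclopropane-1-carbaldehyde
Conditions: p-TsOH·H2O (cat.), THF/H2O (4:1), rt
Reagents that add atoms: water, O
Why: Acid-catalysed acetal hydrolysis, mild enough for the lactone, the Z alkene and the trans-cyclopropane to survive.

Step 6
Reactants: 8 3-(triisopropylsilyl)prop-2-ynal, 9 allenylboronic acid pinacol ester
Product: 10 (3S)-1-(triisopropylsilyl)hexa-1,5-diyn-3-ol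
Conditions: (S)-TRIP [3,3′-bis(2,4,6-triisopropylphenyl)-1,1′-binaphthyl-2,2′-diyl hydrogen phosphate] (5 mol%), 4 Å MS, toluene, 0 °C; aqueous work-up
Reagents that add atoms: none
Why: Chiral phosphoric acid-catalysed propargylation (allenylboration) through a closed six-membered SE2′ transition state, in which the catalyst directs attack to the Si face of 8 and so sets C14 (S).

Step 7
Reactants: 10 (3S)-1-(triisopropylsilyl)hexa-1,5-diyn-3-ol, 11 1-bromopent-2-yne
Product: 12 (3S)-1-(triisopropylsilyl)undeca-1,5,8-triyn-3-ol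
Conditions: CuI, NaI, Cs2CO3, DMF, rt
Reagents that add atoms: none
Why: Copper acetylide substitution of the propargylic bromide (SN2) builds the skipped diyne, since only the terminal alkyne of 10 forms an acetylide and the silyl-capped one is inert.

Step 8
Reactants: 12 (3S)-1-(triisopropylsilyl)undeca-1,5,8-triyn-3-ol
Product: 13 (3S,5Z,8Z)-1-(triisopropylsilyl)undeca-5,8-dien-1-yn-3-ol
Conditions: H2 (1 atm), Pd/CaCO3 poisoned with Pb(OAc)2 (Lindlar catalyst), quinoline, EtOAc, rt
Reagents that add atoms: none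
Why: Lindlar semi-hydrogenation adds H2 syn to the two dialkyl alkynes to give both Z alkenes, while the bulky silyl-capped alkyne is too hindered to be reduced.

Step 9
Reactants: 13 (3S,5Z,8Z)-1-(triisopropylsilyl)undeca-5,8-dien-1-yn-3-ol
Product: 14 (3S,5Z,8Z)-undeca-5,8-dien-1-yn-3-ol
Conditions: Bu4NF, THF, 0 °C
Reagents that add atoms: none
Why: Fluoride-induced protodesilylation of the C(sp)–Si bond, which leaves the skipped Z,Z-diene and the carbinol centre untouched.

Step 10
Reactants: 14 (3S,5Z,8Z)-undeca-5,8-dien-1-yn-3-ol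
Product: 15 tert-butyldimethyl{[(3S,5Z,8Z)-undeca-5,8-dien-1-yn-3-yl]oxy}silane
Conditions: TBSCl, imidazole, DMF, rt
Reagents that add atoms: tert-butyldimethylsilyl chloride, CC(C)(C)[Si](C)(C)Cl
Why: Imidazole-promoted silylation of the secondary alcohol, a standard protection that does not touch the terminal alkyne.

Step 11
Reactants: 15 tert-butyldimethyl{[(3S,5Z,8Z)-undeca-5,8-dien-1-yn-3-yl]oxy}silane, 7 (1R,2R)-2-[(2R,4Z)-8-oxo-3,6,7,8-tetrahydro-2H-oxocin-2-yl]cyclopropane-1-carbaldehyde
Product: 18 (5Z,8R)-8-[(1R,2R)-2-[(1R,2E,4S,6Z,9Z)-4-(tert-butyldimethylsilyloxy)-1-hydroxydodeca-2,6,9-trien-1-yl]cyclopropyl]-3,4,7,8-tetrahydro-2H-oxocin-2-one, via alkenylborane 16 (not isolated), via alkenylzinc 17 (not isolated)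
Conditions: 15 (1.3 equiv), Cy2BH, toluene, 0 °C → rt; Me2Zn, −78 °C; (+)-MIB (5 mol%), then 7, −78 → −10 °C; aq NH4Cl
Reagents that add atoms: none
Why: syn-Hydroboration of the terminal alkyne (E-alkenylborane), boron-to-zinc transmetalation with retention and amino-alcohol-catalysed alkenylzinc addition to the aldehyde, in which the (+)-MIB–zinc catalyst delivers the alkenyl group to the Re face of 7 and sets C11 (R) while the lactone is inert to organozinc reagents.

Step 12
Reactants: 18 (5Z,8R)-8-[(1R,2R)-2-[(1R,2E,4S,6Z,9Z)-4-(tert-butyldimethylsilyloxy)-1-hydroxydodeca-2,6,9-trien-1-yl]cyclopropyl]-3,4,7,8-tetrahydro-2H-oxocin-2-one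
Product: 19 (5Z,8R)-8-[(1R,2R)-2-[(1R,2E,4S,6Z,9Z)-1,4-dihydroxydodeca-2,6,9-trien-1-yl]cyclopropyl]-3,4,7,8-tetrahydro-2H-oxocin-2-one
Conditions: HF·pyridine, pyridine, THF, 0 °C → rt
Reagents that add atoms: none
Why: Fluoride-mediated cleavage of the silyl ether under buffered conditions that spare the lactone and both allylic alcohols.

**Compound list**

1 | (E)-4,4-dimethoxybut-2-enal | COC(OC)/C=C/C=O | starting material
2 | (E)-4,4-dimethoxybut-2-en-1-ol | COC(OC)/C=C/CO | intermediate
3 | [(1R,2R)-2-(dimethoxymethyl)cyclopropyl]methanol | COC(OC)[C@@H]1C[C@H]1CO | intermediate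
4 | (1R,2R)-2-(dimethoxymethyl)cyclopropane-1-carbaldehyde | COC(OC)[C@@H]1C[C@H]1C=O | intermediate
5 | vinylcyclopropane (ethenylcyclopropane) | C=CC1CC1 | starting material
6 | (5Z,8R)-8-[(1R,2R)-2-(dimethoxymethyl)cyclopropyl]-3,4,7,8-tetrahydro-2H-oxocin-2-one | COC(OC)[C@@H]1C[C@H]1[C@H]1C/C=C\CCC(=O)O1 | intermediate
7 | (1R,2R)-2-[(2R,4Z)-8-oxo-3,6,7,8-tetrahydro-2H-oxocin-2-yl]cyclopropane-1-carbaldehyde | O=C[C@@H]1C[C@H]1[C@H]1C/C=C\CCC(=O)O1 | intermediate
8 | 3-(triisopropylsilyl)prop-2-ynal | O=CC#C[Si](C(C)C)(C(C)C)C(C)C | starting material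
9 | allenylboronic acid pinacol ester (4,4,5,5-tetramethyl-2-(propa-1,2-dien-1-yl)-1,3,2-dioxaborolane) | C=C=CB1OC(C)(C)C(C)(C)O1 | starting material
10 | (3S)-1-(triisopropylsilyl)hexa-1,5-diyn-3-ol | C#CC[C@H](O)C#C[Si](C(C)C)(C(C)C)C(C)C | intermediate
11 | 1-bromopent-2-yne | CCC#CCBr | starting material
12 | (3S)-1-(triisopropylsilyl)undeca-1,5,8-triyn-3-ol | CCC#CCC#CC[C@H](O)C#C[Si](C(C)C)(C(C)C)C(C)C | intermediate
13 | (3S,5Z,8Z)-1-(triisopropylsilyl)undeca-5,8-dien-1-yn-3-ol | CC/C=C\C/C=C\C[C@H](O)C#C[Si](C(C)C)(C(C)C)C(C)C | intermediate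
14 | (3S,5Z,8Z)-undeca-5,8-dien-1-yn-3-ol | CC/C=C\C/C=C\C[C@H](O)C#C | intermediate
15 | tert-butyldimethyl{[(3S,5Z,8Z)-undeca-5,8-dien-1-yn-3-yl]oxy}silane | CC/C=C\C/C=C\C[C@H](O[Si](C)(C)C(C)(C)C)C#C | intermediate
16 | [(1E,3S,5Z,8Z)-3-(tert-butyldimethylsilyloxy)undeca-1,5,8-trien-1-yl]dicyclohexylborane | CC/C=C\C/C=C\C[C@H](O[Si](C)(C)C(C)(C)C)/C=C/B(C1CCCCC1)C1CCCCC1 | intermediate
17 | [(1E,3S,5Z,8Z)-3-(tert-butyldimethylsilyloxy)undeca-1,5,8-trien-1-yl](methyl)zinc | CC/C=C\C/C=C\C[C@H](O[Si](C)(C)C(C)(C)C)/C=C/[Zn]C | intermediate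
18 | (5Z,8R)-8-[(1R,2R)-2-[(1R,2E,4S,6Z,9Z)-4-(tert-butyldimethylsilyloxy)-1-hydroxydodeca-2,6,9-trien-1-yl]cyclopropyl]-3,4,7,8-tetrahydro-2H-oxocin-2-one | CC/C=C\C/C=C\C[C@H](O[Si](C)(C)C(C)(C)C)/C=C/[C@@H](O)[C@@H]1C[C@H]1[C@H]1C/C=C\CCC(=O)O1 | intermediate
19 | (5Z,8R)-8-[(1R,2R)-2-[(1R,2E,4S,6Z,9Z)-1,4-dihydroxydodeca-2,6,9-trien-1-yl]cyclopropyl]-3,4,7,8-tetrahydro-2H-oxocin-2-one | CC/C=C\C/C=C\C[C@H](O)/C=C/[C@@H](O)[C@@H]1C[C@H]1[C@H]1C/C=C\CCC(=O)O1 | target

**Step count and risks**

Total step count: 12. Longest linear sequence: 7 steps (1 → 2 → 3 → 4 → 6 → 7 → 18 → 19; the branch 8 → 10 → 12 → 13 → 14 → 15 → 18 → 19 is also 7).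

Steps most likely to fail:

Step 4 (proposed new method). The opened vinylcyclopropane may be carbonylated or isomerised before the aldehyde inserts, the aldehyde may be decarbonylated, or insertion may occur with poor facial selectivity at C7. The fallback uses known chemistry and sets out from 4. Brown allylation with (+)-Ipc2B(allyl) (Et2O, −78 °C; NaOH, H2O2), which attacks the Re face, gives (1R)-1-[(1R,2R)-2-(dimethoxymethyl)cyclopropyl]but-3-en-1-ol F1. Esterification with pent-4-enoic acid (DCC, DMAP, CH2Cl2) gives (1R)-1-[(1R,2R)-2-(dimethoxymethyl)cyclopropyl]but-3-en-1-yl pent-4-enoate F2. Ring-closing metathesis (second-generation Grubbs catalyst, 1 mM in CH2Cl2, reflux) closes the Z-configured eight-membered lactone and comes back to the route at 6.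

Step 11. Catalyst control over the C11 configuration may be incomplete, methyl may transfer in place of the alkenyl group, or the skipped diene may be hydroborated. The fallback sets out from 15 and sets C11 by ketone reduction instead. Hydrozirconation and iodination (Cp2Zr(H)Cl, THF; then I2) give tert-butyl{[(1E,3S,5Z,8Z)-1-iodoundeca-1,5,8-trien-3-yl]oxy}dimethylsilane F3. Nozaki–Hiyama–Kishi coupling with 7 (CrCl2, NiCl2 cat., DMSO/THF) gives 18 mixed with its C11 epimer (5Z,8R)-8-[(1R,2R)-2-[(1S,2E,4S,6Z,9Z)-4-(tert-butyldimethylsilyloxy)-1-hydroxydodeca-2,6,9-trien-1-yl]cyclopropyl]-3,4,7,8-tetrahydro-2H-oxocin-2-one F4. The mixture is oxidised (Dess–Martin periodinane, NaHCO3, CH2Cl2) to (5Z,8R)-8-[(1R,2R)-2-[(2E,4S,6Z,9Z)-4-(tert-butyldimethylsilyloxy)dodeca-2,6,9-trienoyl]cyclopropyl]-3,4,7,8-tetrahydro-2H-oxocin-2-one F5. Corey–Bakshi–Shibata reduction (Me-CBS, catecholborane, toluene, −78 °C, with the catalyst enantiomer required for R at C11) then comes back to the route at 18.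

Step 6. The very electrophilic ynal may react with the allenylboronate without the catalyst, or the slim alkynyl group may be poorly discriminated, so that enantioselectivity at C14 is eroded. The fallback sets out from 8 and sets C14 by reagent-controlled ketone reduction. Zinc-mediated Barbier propargylation (propargyl bromide, Zn, THF, 0 °C) gives racemic 1-(triisopropylsilyl)hexa-1,5-diyn-3-ol F6. Oxidation (Dess–Martin periodinane, CH2Cl2, 0 °C) gives 1-(triisopropylsilyl)hexa-1,5-diyn-3-one F7. Midland reduction with (S)-Alpine-Borane (THF, rt, neutral conditions so that the propargyl ketone does not isomerise) comes back to the route at 10.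

**Further compounds**

F1 | step 4 | (1R)-1-[(1R,2R)-2-(dimethoxymethyl)cyclopropyl]but-3-en-1-ol | COC(OC)[C@@H]1C[C@H]1[C@H](O)CC=C
F2 | step 4 | (1R)-1-[(1R,2R)-2-(dimethoxymethyl)cyclopropyl]but-3-en-1-yl pent-4-enoate | COC(OC)[C@@H]1C[C@H]1[C@H](OC(=O)CCC=C)CC=C
F3 | step 11 | tert-butyl{[(1E,3S,5Z,8Z)-1-iodoundeca-1,5,8-trien-3-yl]oxy}dimethylsilane | CC/C=C\C/C=C\C[C@H](O[Si](C)(C)C(C)(C)C)/C=C/I
F4 | step 11 | (5Z,8R)-8-[(1R,2R)-2-[(1S,2E,4S,6Z,9Z)-4-(tert-butyldimethylsilyloxy)-1-hydroxydodeca-2,6,9-trien-1-yl]cyclopropyl]-3,4,7,8-tetrahydro-2H-oxocin-2-one | CC/C=C\C/C=C\C[C@H](O[Si](C)(C)C(C)(C)C)/C=C/[C@H](O)[C@@H]1C[C@H]1[C@H]1C/C=C\CCC(=O)O1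
F5 | step 11 | (5Z,8R)-8-[(1R,2R)-2-[(2E,4S,6Z,9Z)-4-(tert-butyldimethylsilyloxy)dodeca-2,6,9-trienoyl]cyclopropyl]-3,4,7,8-tetrahydro-2H-oxocin-2-one | CC/C=C\C/C=C\C[C@H](O[Si](C)(C)C(C)(C)C)/C=C/C(=O)[C@@H]1C[C@H]1[C@H]1C/C=C\CCC(=O)O1
F6 | step 6 | racemic 1-(triisopropylsilyl)hexa-1,5-diyn-3-ol | C#CCC(O)C#C[Si](C(C)C)(C(C)C)C(C)C
F7 | step 6 | 1-(triisopropylsilyl)hexa-1,5-diyn-3-one | C#CCC(=O)C#C[Si](C(C)C)(C(C)C)C(C)C
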